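## Structural features

The target is an octahydro-2H-chromene: an oxane (O, C13, C12, C11, C9, C8) trans-fused along C8–C9 to a cyclohexane, ring B (C8, C9, C10, C5, C6, C7). It is numbered here as a labdane whose ring A is opened between C2 and C3. C13 carries a methyl (C16) and the vinyl group C14=C15, C8 a methyl (C17) and the ring oxygen, C10 a methyl (C20) and the C1H2–C2O2H arm, and C5 the C4(CH3)2–C3O2H arm. Four of the five stereocentres (C8, C9, C10, C5; 8R,9R,10S,5R) are contiguous, and C13 (R) lies across the ring oxygen. In the chair–chair form C16, C17 and C20 are axial on one face, H9 and H5 axial on the other, and the C8 oxygen, C11, C1 and C4 equatorial. Fragile points are the tertiary allylic ether C13–O (ionises with acid), the vinyl group (rules out hydrogenation), and the C3 carboxyl, which sits on a quaternary carbon next to the C5 methine and is hard to reach at the carbonyl. The real difficulty is the quaternary C10, wedged between C9 and C5 (which carries a second quaternary carbon, C4), in the correct relation to C5 and to the C8/C9 fusion. The key step reads C2–C1–C10 as an enal acceptor (C10 is β to the C2 carbonyl), C8=C9 as a trisubstituted alkene donor and the C13 hydroxyl as terminator. Ring B and the oxane then form together from an open chain that carries only C5 and C13.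

## Logic of the disconnections

**24 to 23.** Cut: the O–CH3 bond of the C3 ester. C3 travels as a methyl ester because it must ignore the Lewis acid (a tert-butyl ester could close irreversibly onto C10 as a lactone) and the chlorite oxidation. Gain: the two carboxyls stay differentiated to the end. Demand: cleavage must take place at the methyl carbon, because the carbonyl is shielded by C4 and C5.

**23 to 22.** Cut: the C2–OH bond (oxidation level only). The aldehyde is what the cyclisation leaves behind, so the initiator is reused as the C2 carboxyl. Gain: no extra carbon–carbon bond is needed. Demand: an oxidant that spares the vinyl group and the allylic ether.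

**22 to 20 (through 21).** Cut: C9–C10 and C8–O. This is the only cut that removes both rings and three stereocentres (C8, C9, C10) at once and leaves an acyclic chain. Demand: C9 must add to C10 on one face only, and oxygen must add anti at C8. For this reason 20 is made with a Z-configured C1=C10 bond (formyl cis to C5) and an E-configured C8=C9 bond; constitution and stereocentres are otherwise those of the bare disconnection.

**20 to 19 to 18.** Cut: the C2=O π bond and the two O–Si bonds. The aldehyde is unmasked last so that the strained Z-enal is never carried through basic steps. Gain: 18 is a robust, fully protected chain. Demand: oxidation of the primary allylic alcohol beside a free tertiary allylic alcohol, without Z to E isomerisation.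

**18 to 16 (through 17).** Cut: the two C4–CH3 bonds. Removing them turns the C3/C4/C5 region into a plain β-branched ester that can come from a conjugate addition. Gain: C5 becomes the only stereocentre to set. Demand: two enolate methylations, the second creating a quaternary carbon next to C5.

**16 to 10 + 15.** Cut: C5–C10. One catalyst-controlled 1,4-addition sets C5 and brings in C1, C2, C10 and C20 with the Z geometry already fixed. Gain: a linear trienoate and a four-carbon alkenylboronate. Demand: facial control by the rhodium–BINAP catalyst and retention of alkenyl geometry.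

**15 to 14 to 13 to 11 (through 12).** Cut: C10–B, O–Si, then C10–I with C1–H. Gain: the Z arrangement of C2 and the future C5 comes from a trans-hydroalumination of a propargylic alcohol. Demand: clean retention through iodination and borylation.

**10 to 8 + 9.** Cut: C4=C5. Gain: a standard E-selective olefination supplies C3 and C4. Demand: none beyond E selectivity.

**8 to 6 to 4 + 5 (through 7).** Cut: the aldehyde C5=O (from C≡N) and C6–C7. A two-carbon nitrile anion joins C6 and C5 to the allylic position C7 and is then lowered to the aldehyde. Demand: substitution at the primary carbon without allylic transposition.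

**4 to 3 to 2 to 1.** Cut: C7–Br, C7–O and O–Si. Gain: 1 supplies C7–C9, C11–C17 and the C13 centre ready-made. Demand: oxidation of the E methyl group only, which also fixes the E geometry of C8=C9.

## Other disconnections considered

**Alternative 1:** The cut is C12–C13, with C14 carried as a carboxyl group. Forward, the cis-fused dioxanone A1 is enolised (KN(SiMe3)2, Me3SiCl) and its silyl ketene acetal rearranges [3,3] through a boat to the dihydropyran acid A2: C13 bonds to C12, the C9–O bond is given up and C9=C11 appears.
- In its favour: C13 is created by suprafacial transfer from the C9–O bond, so its configuration is set intramolecularly. The C8–O bond exists beforehand, so no tertiary cation at C8 is involved. On control of C13 it is the equal of the chosen plan (which buys C13 in 1), and on independence from a chiral-pool terpene it is the better.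
- Against it here: ring B with C5, C8, C10 and a tertiary vinyl carbinol at C9 must be built first, with the vinyl group entering cis to the C17 and C20 methyl groups. The lactone must be closed on a di-tertiary diol. The base also removes the acidic C1 protons. Afterwards C9=C11 must be hydrogenated from the face opposite the two methyl groups, C14 taken from acid to vinyl, and two tert-butyl esters removed with acid beside the tertiary allylic ether.
- Comparison: it is mechanistically tidy in the one bond it makes, but it closes one ring and sets one stereocentre where the chosen step closes two rings and sets three. It would be longer by the whole ring B synthesis plus about five finishing steps.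

**Alternative 2:** The cuts are C5–C6 and C9–C10. Forward, the diene A3 (from 1 by allylic oxidation to the aldehyde and methylenation) and the α-methyl enal A4 combine under a protonated oxazaborolidine to give the cyclohexene aldehyde A5.
- In its favour: it is the most convergent option. It sets C5, C9 and C10 in one catalyst-controlled step, and on that count, and on the fact that C5 needs no separate asymmetric step, it is the better of the two plans. Its diene is reached from 1 in about three steps.
- Against it here: A4 is a trisubstituted enal whose β-carbon carries a quaternary carbon, a very reluctant dienophile. The required adduct has the formyl group trans to C11 (formyl exo), which an acyclic diene does not guarantee. C1 must then be homologated by one carbon at a neopentyl quaternary centre, and the C7=C8 alkene must take up the C13 oxygen at C8 with the correct face.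
- Comparison: step count would be similar or slightly higher than the chosen plan. The chosen step moves the problematic quaternary C10 into an intramolecular bond formation, whereas here it depends on the bimolecular reactivity of the most hindered partner.

**Alternative 3:** The cut is O–C13. Forward, constant-current oxidation of the ketene dithioacetal A6 (carbon anode, LiClO4, methanol, 2,6-lutidine) gives a radical cation that the C8 hydroxyl attacks at C13; further oxidation and methanol trapping give the dithio-orthoester A7.
- In its favour: conditions are neutral and mild, and the polarity is reversed (oxygen nucleophile, C13 electrophile), so no cation arises at C8. The bulkier C14 group should prefer the equatorial site, which is the required C13 epimer. On mildness towards the C8 centre it is the equal or the better of the chosen plan.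
- Against it here: ring B with all four contiguous stereocentres and the tertiary C8 alcohol must already exist. C13 is formed without a strong controlling element other than size. The orthoester must then be converted to a vinyl group (hydrolysis, reduction, olefination), and the tert-butyl esters again require acid.
- Comparison: one ring and one stereocentre per key step, against two and three. It would be longer by the ring B synthesis and about four finishing steps.

Key step: step 14

Remark on the chemistry: checked atom by atom against the target (5R,8R,9R,10S,13R; the R centre of (R)-linalool maps onto C13), the constitution and stereocentres of the dienal and of the bicyclic aldehyde need no correction. The one design change is that the dienal is made with a Z-configured C1=C10 bond, because only then does allylic strain fix the conformation about C5–C10.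

## Route

Step 1
Reactants: 1 (R)-linalool, (3R)-3,7-dimethylocta-1,6-dien-3-ol
Product: 2 triethyl{[(3R)-3,7-dimethylocta-1,6-dien-3-yl]oxy}silane
Conditions: Et3SiOTf, 2,6-lutidine, CH2Cl2, −78 → 0 °C
Reagents that add atoms: triethylsilyl trifluoromethanesulfonate, CC[Si](CC)(CC)OS(=O)(=O)C(F)(F)F
Why: Silylation of a tertiary alcohol with a silyl triflate and a hindered base; the ether removes the only acidic proton ahead of the carbanion and enolate steps, and C13 is not touched.

Step 2
Reactants: 2 triethyl{[(3R)-3,7-dimethylocta-1,6-dien-3-yl]oxy}silane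
Product: 3 (2E,6R)-2,6-dimethyl-6-[(triethylsilyl)oxy]octa-2,7-dien-1-ol
Conditions: SeO2 (0.3 equiv), t-BuOOH, salicylic acid (cat.), CH2Cl2, 0 °C → rt
Reagents that add atoms: tert-butyl hydroperoxide, CC(C)(C)OO (terminal oxidant; the oxygen is passed on by selenium dioxide, O=[Se]=O)
Why: Selenium dioxide allylic oxidation (ene reaction, then [2,3]-shift) selects the E methyl group of the trisubstituted alkene, which makes C7 functional and fixes the E geometry of the future C8=C9 bond; the vinyl group has no allylic hydrogen and should stay inert.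

Step 3
Reactants: 3 (2E,6R)-2,6-dimethyl-6-[(triethylsilyl)oxy]octa-2,7-dien-1-ol
Product: 4 {[(3R,6E)-8-bromo-3,7-dimethylocta-1,6-dien-3-yl]oxy}(triethyl)silane
Conditions: CBr4, PPh3, 2,6-lutidine (0.2 equiv), CH2Cl2, −20 → 0 °C
Reagents that add atoms: carbon tetrabromide, BrC(Br)(Br)Br
Why: Appel bromination of a primary allylic alcohol under buffered, near-neutral conditions; substitution at the primary carbon keeps the alkene geometry and the silyl ether.

Step 4
Reactants: 4 {[(3R,6E)-8-bromo-3,7-dimethylocta-1,6-dien-3-yl]oxy}(triethyl)silane; 5 acetonitrile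
Product: 6 (4E,8R)-4,8-dimethyl-8-[(triethylsilyl)oxy]deca-4,9-dienenitrile
Conditions: n-BuLi, MeCN (3 equiv), THF, −78 °C; then 4, −78 → −20 °C
Reagents that add atoms: none
Why: SN2 alkylation of lithioacetonitrile by the primary allylic bromide forms C6–C7 and brings in C5 at the carboxyl oxidation level; the excess anion suppresses double alkylation, and attack at the unhindered CH2Br should leave the alkene in place.

Step 5
Reactants: 6 (4E,8R)-4,8-dimethyl-8-[(triethylsilyl)oxy]deca-4,9-dienenitrile
Product: 8 (4E,8R)-4,8-dimethyl-8-[(triethylsilyl)oxy]deca-4,9-dienal, via N-diisobutylaluminio aldimine 7 (not isolated)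
Conditions: i-Bu2AlH (1.2 equiv), CH2Cl2, −78 °C; aq. potassium sodium tartrate
Reagents that add atoms: water, O
Why: Partial reduction of a nitrile stops at the aluminium aldimine, which hydrolyses to the aldehyde on work-up; nothing else in 6 is reducible at −78 °C.

Step 6
Reactants: 8 (4E,8R)-4,8-dimethyl-8-[(triethylsilyl)oxy]deca-4,9-dienal; 9 trimethyl phosphonoacetate
Product: 10 methyl (2E,6E,10R)-6,10-dimethyl-10-[(triethylsilyl)oxy]dodeca-2,6,11-trienoate
Conditions: NaH, THF, 0 °C → rt
Reagents that add atoms: none
Why: Horner–Wadsworth–Emmons olefination of an unhindered aldehyde with a stabilised phosphonate anion should give the E enoate, which is the acceptor for step 10 and supplies C3 and C4.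

Step 7
Reactants: 11 but-2-yn-1-ol
Product: 13 (2Z)-3-iodobut-2-en-1-ol, via sodium alkenylalanate 12 (not isolated)
Conditions: NaAlH2(OCH2CH2OCH3)2, THF, 0 °C → rt; then I2, −78 °C
Reagents that add atoms: iodine, II
Why: Alkoxide-directed trans-hydroalumination of the propargylic alcohol places aluminium on the distal carbon, cis to CH2O, in a five-membered alanate; iodination with retention gives the Z iodide, which is the source of the Z relation between C2 and C5.

Step 8
Reactants: 13 (2Z)-3-iodobut-2-en-1-ol
Product: 14 tert-butyl{[(2Z)-3-iodobut-2-en-1-yl]oxy}dimethylsilane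
Conditions: t-BuMe2SiCl, imidazole, CH2Cl2, 0 °C → rt
Reagents that add atoms: tert-butyldimethylsilyl chloride, CC(C)(C)[Si](C)(C)Cl
Why: Standard silylation of a primary alcohol; the ether keeps the future C2 oxygen out of the borylation, the aqueous base of step 10 and the methylations.

Step 9
Reactants: 14 tert-butyl{[(2Z)-3-iodobut-2-en-1-yl]oxy}dimethylsilane
Product: 15 tert-butyl(dimethyl){[(2E)-3-(4,4,5,5-tetramethyl-1,3,2-dioxaborolan-2-yl)but-2-en-1-yl]oxy}silane (boron cis to CH2OSi; E only because methyl outranks boron)
Conditions: bis(pinacolato)diboron, PdCl2(PPh3)2 (3 mol %), PPh3, KOPh, toluene, 50 °C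
Reagents that add atoms: bis(pinacolato)diboron, CC1(C)OB(OC1(C)C)B1OC(C)(C)C(C)(C)O1
Why: Miyaura borylation of an alkenyl iodide proceeds with retention at the sp2 carbon, so boron stays cis to the silyloxymethyl group.

Step 10
Reactants: 10 methyl (2E,6E,10R)-6,10-dimethyl-10-[(triethylsilyl)oxy]dodeca-2,6,11-trienoate; 15 tert-butyl(dimethyl){[(2E)-3-(4,4,5,5-tetramethyl-1,3,2-dioxaborolan-2-yl)but-2-en-1-yl]oxy}silane
Product: 16 methyl (3S,6E,10R)-3-[(2Z)-4-{[tert-butyl(dimethyl)silyl]oxy}but-2-en-2-yl]-6,10-dimethyl-10-[(triethylsilyl)oxy]dodeca-6,11-dienoate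
Conditions: [Rh(OH)(cod)]2 (2.5 mol %), (R)-BINAP (6 mol %), 15 (2.5 equiv), K3PO4 (0.5 equiv), dioxane–H2O (10:1), 50 °C
Reagents that add atoms: none
Why: Rhodium-catalysed asymmetric 1,4-addition of an alkenylboronate (Hayashi–Miyaura reaction) forms C5–C10 and sets C5; the alkenyl–rhodium species keeps its geometry, so C2 ends cis to C5. The (R)-ligand is chosen because the empirical facial model for E acceptors has the (S)-ligand add to the α-si face, and the α-re face is needed here. The centre is 3S in 16 and becomes R without spatial change once C4 is quaternary.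

Step 11
Reactants: 16 methyl (3S,6E,10R)-3-[(2Z)-4-{[tert-butyl(dimethyl)silyl]oxy}but-2-en-2-yl]-6,10-dimethyl-10-[(triethylsilyl)oxy]dodeca-6,11-dienoate
Product: 18 methyl (3R,6E,10R)-3-[(2Z)-4-{[tert-butyl(dimethyl)silyl]oxy}but-2-en-2-yl]-2,2,6,10-tetramethyl-10-[(triethylsilyl)oxy]dodeca-6,11-dienoate, via monomethyl ester 17 (not isolated)
Conditions: LiN(i-Pr)2, THF, −78 °C, MeI; then LiN(i-Pr)2, DMPU, MeI, −78 → 0 °C
Reagents that add atoms: iodomethane, CI
Why: Two successive ester enolate methylations build the quaternary C4; the first new centre is erased by the second, C5 has no acidic hydrogen and cannot epimerise, and the small electrophile tolerates the hindered second enolate.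

Step 12
Reactants: 18 methyl (3R,6E,10R)-3-[(2Z)-4-{[tert-butyl(dimethyl)silyl]oxy}but-2-en-2-yl]-2,2,6,10-tetramethyl-10-[(triethylsilyl)oxy]dodeca-6,11-dienoate
Product: 19 methyl (3R,6E,10R)-10-hydroxy-3-[(2Z)-4-hydroxybut-2-en-2-yl]-2,2,6,10-tetramethyldodeca-6,11-dienoate
Conditions: Bu4NF, AcOH (1:1), THF, 0 → 40 °C
Reagents that add atoms: none
Why: Fluoride cleaves both silyl ethers; buffering with acetic acid avoids free alkoxide, so the Z-allylic oxygen should not attack the hindered ester and the tertiary allylic alcohol is not exposed to strong acid.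

Step 13
Reactants: 19 methyl (3R,6E,10R)-10-hydroxy-3-[(2Z)-4-hydroxybut-2-en-2-yl]-2,2,6,10-tetramethyldodeca-6,11-dienoate
Product: 20 methyl (3R,6E,10R)-10-hydroxy-2,2,6,10-tetramethyl-3-[(2Z)-4-oxobut-2-en-2-yl]dodeca-6,11-dienoate
Conditions: TEMPO (10 mol %), PhI(OAc)2, CH2Cl2, 0 °C → rt; used at once
Reagents that add atoms: none
Why: Oxoammonium oxidation takes only the primary allylic alcohol (the tertiary one cannot be oxidised) and is a mild, near-neutral method that should leave the Z-enal geometry intact.

Step 14
Reactants: 20 methyl (3R,6E,10R)-10-hydroxy-2,2,6,10-tetramethyl-3-[(2Z)-4-oxobut-2-en-2-yl]dodeca-6,11-dienoate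
Product: 22 methyl 2-[(2R,4aR,5S,6R,8aR)-2-ethenyl-2,5,8a-trimethyl-5-(2-oxoethyl)octahydro-2H-chromen-6-yl]-2-methylpropanoate, via chloro(methyl)aluminium enolate 21 (not isolated)
Conditions: Me2AlCl (2.5 equiv), CH2Cl2, −78 → −40 °C; aq. NaHCO3, potassium sodium tartrate
Reagents that add atoms: none
Why: Me2AlCl turns the C13 hydroxyl into its aluminium alkoxide (methane) and binds the C2 aldehyde, so C10 becomes the end of an oxy-allyl cation; C9 of the C8=C9 alkene adds to C10 and the tertiary C8 cation is taken by the C13 oxygen, giving enolate 21, which is protonated at C1 on work-up. The closest known reaction type is the Lewis-acid-promoted conjugate addition of alkenes to enals and enones, run as a cation–olefin cascade with oxygen termination. Ring B closes 6-endo with respect to the C8=C9 donor (exo with respect to the C1=C10 acceptor) through a chair, and the oxane closes as a six-membered ring by anti attack of oxygen at C8, again endo to the former C8=C9 bond. C10 is controlled by C5: with the formyl group cis to C5, allylic strain holds H5 in the enal plane, the C4 group and the C6 tether lie on opposite faces, and C9 can reach C10 only from the C6 face, anti to C4, which puts C20 axial and C1 equatorial; in the E isomer the position cis to C5 is hydrogen and this lock is absent. C9 and C8 follow from the E geometry of C8=C9 and anti addition in the chair–chair array (H9 axial, C11 and oxygen equatorial, C17 axial), and C13 is carried through unchanged. Addition at the aldehyde carbon would need an eight-membered ring, and attack of the ester carbonyl on C10 is reversible with a methyl ester. The step needs the Z geometry to last until the C–C bond forms and the C8 cation to be trapped before it loses a proton; the low temperature, the proton-scavenging methylaluminium reagent and the oxygen sitting six atoms from C8 are there to secure this.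

Step 15
Reactants: 22 methyl 2-[(2R,4aR,5S,6R,8aR)-2-ethenyl-2,5,8a-trimethyl-5-(2-oxoethyl)octahydro-2H-chromen-6-yl]-2-methylpropanoate
Product: 23 [(2R,4aR,5S,6R,8aR)-2-ethenyl-6-(1-methoxy-2-methyl-1-oxopropan-2-yl)-2,5,8a-trimethyloctahydro-2H-chromen-5-yl]acetic acid
Conditions: NaClO2, NaH2PO4, 2-methyl-2-butene, t-BuOH–H2O, 0 °C → rt
Reagents that add atoms: sodium chlorite, [Na+].[O-]Cl=O
Why: Pinnick oxidation converts the aldehyde to the acid at buffered pH; the alkene scavenger removes hypochlorous acid, so the vinyl group and the tertiary allylic ether should survive.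

Step 16
Reactants: 23 [(2R,4aR,5S,6R,8aR)-2-ethenyl-6-(1-methoxy-2-methyl-1-oxopropan-2-yl)-2,5,8a-trimethyloctahydro-2H-chromen-5-yl]acetic acid
Product: 24 2-[(2R,4aR,5S,6R,8aR)-5-(carboxymethyl)-2-ethenyl-2,5,8a-trimethyloctahydro-2H-chromen-6-yl]-2-methylpropanoic acid
Conditions: NaSEt (5 equiv), DMF, 90 °C; then cold 1 M HCl to pH 3
Reagents that add atoms: none
Why: SN2 dealkylation of a methyl ester by thiolate attacks the unhindered methyl carbon, not the shielded carbonyl; the conditions are basic, which the tertiary allylic ether and the vinyl group tolerate, and no stereocentre is enolisable.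

## Compound list

1 | (R)-linalool, (3R)-3,7-dimethylocta-1,6-dien-3-ol | CC(C)=CCC[C@@](C)(O)C=C | starting material
2 | triethyl{[(3R)-3,7-dimethylocta-1,6-dien-3-yl]oxy}silane | CC(C)=CCC[C@@](C)(O[Si](CC)(CC)CC)C=C | intermediate
3 | (2E,6R)-2,6-dimethyl-6-[(triethylsilyl)oxy]octa-2,7-dien-1-ol | OC/C(C)=C/CC[C@@](C)(O[Si](CC)(CC)CC)C=C | intermediate
4 | {[(3R,6E)-8-bromo-3,7-dimethylocta-1,6-dien-3-yl]oxy}(triethyl)silane | BrC/C(C)=C/CC[C@@](C)(O[Si](CC)(CC)CC)C=C | intermediate
5 | acetonitrile | CC#N | starting material
6 | (4E,8R)-4,8-dimethyl-8-[(triethylsilyl)oxy]deca-4,9-dienenitrile | N#CCC/C(C)=C/CC[C@@](C)(O[Si](CC)(CC)CC)C=C | intermediate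
7 | N-(diisobutylaluminio) aldimine of 8 | CC(C)C[Al](CC(C)C)N=CCC/C(C)=C/CC[C@@](C)(O[Si](CC)(CC)CC)C=C | intermediate (not isolated)
8 | (4E,8R)-4,8-dimethyl-8-[(triethylsilyl)oxy]deca-4,9-dienal | O=CCC/C(C)=C/CC[C@@](C)(O[Si](CC)(CC)CC)C=C | intermediate
9 | trimethyl phosphonoacetate | COC(=O)CP(=O)(OC)OC | starting material
10 | methyl (2E,6E,10R)-6,10-dimethyl-10-[(triethylsilyl)oxy]dodeca-2,6,11-trienoate | COC(=O)/C=C/CC/C(C)=C/CC[C@@](C)(O[Si](CC)(CC)CC)C=C | intermediate
11 | but-2-yn-1-ol | CC#CCO | starting material
12 | sodium 2,2-bis(2-methoxyethoxy)-3-methyl-2,5-dihydro-1,2-oxaluminol-2-uide (cyclic alkenylalanate) | CC1=CCO[Al-]1(OCCOC)OCCOC.[Na+] | intermediate (not isolated)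
13 | (2Z)-3-iodobut-2-en-1-ol | C/C(I)=C/CO | intermediate
14 | tert-butyl{[(2Z)-3-iodobut-2-en-1-yl]oxy}dimethylsilane | C/C(I)=C/CO[Si](C)(C)C(C)(C)C | intermediate
15 | tert-butyl(dimethyl){[(2E)-3-(4,4,5,5-tetramethyl-1,3,2-dioxaborolan-2-yl)but-2-en-1-yl]oxy}silane (boron cis to CH2OSi) | C/C(B1OC(C)(C)C(C)(C)O1)=C/CO[Si](C)(C)C(C)(C)C | intermediate
16 | methyl (3S,6E,10R)-3-[(2Z)-4-{[tert-butyl(dimethyl)silyl]oxy}but-2-en-2-yl]-6,10-dimethyl-10-[(triethylsilyl)oxy]dodeca-6,11-dienoate | CC(C)(C)[Si](C)(C)OC/C=C(/C)[C@H](CC(=O)OC)CC/C(C)=C/CC[C@@](C)(O[Si](CC)(CC)CC)C=C | intermediate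
17 | methyl (3S,6E,10R)-3-[(2Z)-4-{[tert-butyl(dimethyl)silyl]oxy}but-2-en-2-yl]-2,6,10-trimethyl-10-[(triethylsilyl)oxy]dodeca-6,11-dienoate (both C2 epimers) | CC(C)(C)[Si](C)(C)OC/C=C(/C)[C@H](C(C)C(=O)OC)CC/C(C)=C/CC[C@@](C)(O[Si](CC)(CC)CC)C=C | intermediate (not isolated)
18 | methyl (3R,6E,10R)-3-[(2Z)-4-{[tert-butyl(dimethyl)silyl]oxy}but-2-en-2-yl]-2,2,6,10-tetramethyl-10-[(triethylsilyl)oxy]dodeca-6,11-dienoate | CC(C)(C)[Si](C)(C)OC/C=C(/C)[C@H](C(C)(C)C(=O)OC)CC/C(C)=C/CC[C@@](C)(O[Si](CC)(CC)CC)C=C | intermediate
19 | methyl (3R,6E,10R)-10-hydroxy-3-[(2Z)-4-hydroxybut-2-en-2-yl]-2,2,6,10-tetramethyldodeca-6,11-dienoate | OC/C=C(/C)[C@H](C(C)(C)C(=O)OC)CC/C(C)=C/CC[C@@](C)(O)C=C | intermediate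
20 | methyl (3R,6E,10R)-10-hydroxy-2,2,6,10-tetramethyl-3-[(2Z)-4-oxobut-2-en-2-yl]dodeca-6,11-dienoate | O=C/C=C(/C)[C@H](C(C)(C)C(=O)OC)CC/C(C)=C/CC[C@@](C)(O)C=C | intermediate
21 | chloro(methyl)aluminium enolate of 22 | C=C[C@@]1(C)CC[C@@H]2[C@@](C)(C=CO[Al](C)Cl)[C@H](C(C)(C)C(=O)OC)CC[C@@]2(C)O1 | intermediate (not isolated)
22 | methyl 2-[(2R,4aR,5S,6R,8aR)-2-ethenyl-2,5,8a-trimethyl-5-(2-oxoethyl)octahydro-2H-chromen-6-yl]-2-methylpropanoate | C=C[C@@]1(C)CC[C@@H]2[C@@](C)(CC=O)[C@H](C(C)(C)C(=O)OC)CC[C@@]2(C)O1 | intermediate
23 | [(2R,4aR,5S,6R,8aR)-2-ethenyl-6-(1-methoxy-2-methyl-1-oxopropan-2-yl)-2,5,8a-trimethyloctahydro-2H-chromen-5-yl]acetic acid | C=C[C@@]1(C)CC[C@@H]2[C@@](C)(CC(=O)O)[C@H](C(C)(C)C(=O)OC)CC[C@@]2(C)O1 | intermediate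
24 | 2-[(2R,4aR,5S,6R,8aR)-5-(carboxymethyl)-2-ethenyl-2,5,8a-trimethyloctahydro-2H-chromen-6-yl]-2-methylpropanoic acid | C=C[C@@]1(C)CC[C@@H]2[C@@](C)(CC(=O)O)[C@H](C(C)(C)C(=O)O)CC[C@@]2(C)O1 | target

## Step count and least certain steps

Total step count: 16. Longest linear sequence: 13 steps (steps 1–6 and 10–16, from 1 to 24); the boronate branch (steps 7–9) adds 3.

**Step 14 (key step).** The most likely failure is interruption of the cascade after the first ring. Oxygen has to close onto the tertiary C8 through a chair that sets the C16 and C17 methyl groups 1,3-diaxial, whereas loss of a proton from C8 carries no such cost. A second weakness is relaxation of the aluminium-bound Z-enal to the E isomer before the ring closes, which would erode the ratio at C10.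

Fallback (sets out from 20, returns to the route at 23): the two ring closures are separated. Me2AlCl at −78 °C is used only for the C9–C10 bond, and the ring B aldehyde methyl 2-{(1R,2R,3S)-3-[(3R)-3-hydroxy-3-methylpent-4-en-1-yl]-2-methyl-4-methylidene-2-(2-oxoethyl)cyclohexyl}-2-methylpropanoate F1 is taken on as formed (exocyclic C8=C17 alkene; positional isomers of this double bond converge in the next operation). The oxane is then closed by intramolecular oxymercuration with Hg(OCOCF3)2 (divalent mercury) in THF at −20 °C, a closure known for labd-8(17)-en-13-ols, giving {[(2R,4aR,5S,6R,8aR)-2-ethenyl-6-(1-methoxy-2-methyl-1-oxopropan-2-yl)-2,5-dimethyl-5-(2-oxoethyl)octahydro-2H-chromen-8a-yl]methyl}mercury trifluoroacetate F2. Without isolation, NaBH4 in aqueous NaOH removes mercury and reduces the aldehyde, giving methyl 2-[(2R,4aR,5S,6R,8aR)-2-ethenyl-5-(2-hydroxyethyl)-2,5,8a-trimethyloctahydro-2H-chromen-6-yl]-2-methylpropanoate F3. TEMPO (cat.), NaOCl (cat.) and NaClO2 in buffered acetonitrile then oxidise the primary alcohol to 23.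

**Step 10.** The most likely failure is slow transfer and insertion of the α-branched alkenyl group on a weakly activated acyclic enoate, so that protodeboronation consumes 15 and facial discrimination falls.

Fallback (sets out from 8 and 14, returns at 16): the stereocentre is set by an auxiliary. Olefination of 8 with diethyl {2-oxo-2-[(4R)-2-oxo-4-phenyl-1,3-oxazolidin-3-yl]ethyl}phosphonate (LiCl, i-Pr2NEt, MeCN) should give (4R)-3-[(2E,6E,10R)-6,10-dimethyl-10-[(triethylsilyl)oxy]dodeca-2,6,11-trienoyl]-4-phenyl-1,3-oxazolidin-2-one F4. Iodide 14 is converted with t-BuLi (−78 °C) and MgBr2·OEt2 into bromo{(2Z)-4-[(tert-butyldimethylsilyl)oxy]but-2-en-2-yl}magnesium F5, with retention. Addition of F5 with CuBr·SMe2 in THF at −40 °C to the chelated imide takes place anti to the phenyl group, the same face as in step 10, to give (4R)-3-[(3S,6E)-3-[(2Z)-4-{[tert-butyl(dimethyl)silyl]oxy}but-2-en-2-yl]-6,10-dimethyl-10-[(triethylsilyl)oxy]dodeca-6,11-dienoyl]-4-phenyl-1,3-oxazolidin-2-one (10R) F6. NaOMe in methanol at 0 °C releases the auxiliary and gives 16.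

**Step 2.** The most likely failure is incomplete conversion together with over-oxidation to the enal and partial loss of the silyl ether under the acidic selenium conditions, so that material throughput at the very start is poor.

Fallback (sets out from 2, returns at 3): the E-allylic alcohol is rebuilt by cleavage and olefination. m-CPBA (CH2Cl2, NaHCO3, 0 °C) epoxidises the trisubstituted alkene first, giving triethyl{[(3R)-5-(3,3-dimethyloxiran-2-yl)-3-methylpent-1-en-3-yl]oxy}silane F7. HIO4 in THF–water cleaves it to (4R)-4-methyl-4-[(triethylsilyl)oxy]hex-5-enal F8. The stabilised ylide Ph3P=C(CH3)CO2Et gives ethyl (2E,6R)-2,6-dimethyl-6-[(triethylsilyl)oxy]octa-2,7-dienoate F9 with E selectivity, and i-Bu2AlH (CH2Cl2, −78 °C) reduces it to 3.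

**Step 16.** The most likely failure is sluggish dealkylation: the carboxylate already present lowers the reactivity of the molecule towards a second anionic reagent, and prolonged heating with thiolate invites decomposition.

Fallback (sets out from 22, returns at 24, replacing steps 15 and 16): the ester is taken through the alcohol. LiAlH4 in THF reduces both the aldehyde and the hindered ester to 2-[(2R,4aR,5S,6R,8aR)-2-ethenyl-6-(1-hydroxy-2-methylpropan-2-yl)-2,5,8a-trimethyloctahydro-2H-chromen-5-yl]ethan-1-ol F10. TEMPO (cat.), NaOCl (cat.) and NaClO2 in buffered acetonitrile at 35 °C oxidise both primary alcohols to the diacid 24, so no acyl substitution at the shielded carbonyl is needed.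

## Further compounds

F1 | step 14 | methyl 2-{(1R,2R,3S)-3-[(3R)-3-hydroxy-3-methylpent-4-en-1-yl]-2-methyl-4-methylidene-2-(2-oxoethyl)cyclohexyl}-2-methylpropanoate | C=C[C@](C)(O)CC[C@@H]1[C@@](C)(CC=O)[C@H](C(C)(C)C(=O)OC)CCC1=C
F2 | step 14 | {[(2R,4aR,5S,6R,8aR)-2-ethenyl-6-(1-methoxy-2-methyl-1-oxopropan-2-yl)-2,5-dimethyl-5-(2-oxoethyl)octahydro-2H-chromen-8a-yl]methyl}mercury trifluoroacetate | C=C[C@@]1(C)CC[C@@H]2[C@@](C)(CC=O)[C@H](C(C)(C)C(=O)OC)CC[C@@]2(C[Hg]OC(=O)C(F)(F)F)O1
F3 | step 14 | methyl 2-[(2R,4aR,5S,6R,8aR)-2-ethenyl-5-(2-hydroxyethyl)-2,5,8a-trimethyloctahydro-2H-chromen-6-yl]-2-methylpropanoate | C=C[C@@]1(C)CC[C@@H]2[C@@](C)(CCO)[C@H](C(C)(C)C(=O)OC)CC[C@@]2(C)O1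
F4 | step 10 | (4R)-3-[(2E,6E,10R)-6,10-dimethyl-10-[(triethylsilyl)oxy]dodeca-2,6,11-trienoyl]-4-phenyl-1,3-oxazolidin-2-one | O=C(/C=C/CC/C(C)=C/CC[C@@](C)(O[Si](CC)(CC)CC)C=C)N1[C@H](c2ccccc2)COC1=O
F5 | step 10 | bromo{(2Z)-4-[(tert-butyldimethylsilyl)oxy]but-2-en-2-yl}magnesium (magnesium cis to CH2OSi) | C/C([Mg]Br)=C/CO[Si](C)(C)C(C)(C)C
F6 | step 10 | (4R)-3-[(3S,6E,10R)-3-[(2Z)-4-{[tert-butyl(dimethyl)silyl]oxy}but-2-en-2-yl]-6,10-dimethyl-10-[(triethylsilyl)oxy]dodeca-6,11-dienoyl]-4-phenyl-1,3-oxazolidin-2-one | CC(C)(C)[Si](C)(C)OC/C=C(/C)[C@H](CC(=O)N1[C@H](c2ccccc2)COC1=O)CC/C(C)=C/CC[C@@](C)(O[Si](CC)(CC)CC)C=C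
F7 | step 2 | triethyl{[(3R)-5-(3,3-dimethyloxiran-2-yl)-3-methylpent-1-en-3-yl]oxy}silane (both oxirane epimers) | CC1(C)OC1CC[C@@](C)(O[Si](CC)(CC)CC)C=C
F8 | step 2 | (4R)-4-methyl-4-[(triethylsilyl)oxy]hex-5-enal | O=CCC[C@@](C)(O[Si](CC)(CC)CC)C=C
F9 | step 2 | ethyl (2E,6R)-2,6-dimethyl-6-[(triethylsilyl)oxy]octa-2,7-dienoate | CCOC(=O)/C(C)=C/CC[C@@](C)(O[Si](CC)(CC)CC)C=C
F10 | step 16 | 2-[(2R,4aR,5S,6R,8aR)-2-ethenyl-6-(1-hydroxy-2-methylpropan-2-yl)-2,5,8a-trimethyloctahydro-2H-chromen-5-yl]ethan-1-ol | C=C[C@@]1(C)CC[C@@H]2[C@@](C)(CCO)[C@H](C(C)(C)CO)CC[C@@]2(C)O1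
A1 | alternative 1 | tert-butyl 2-[8-(2-tert-butoxy-2-oxoethyl)-8a-ethenyl-3,4a,8-trimethyl-2-oxooctahydro-2H-1,4-benzodioxin-7-yl]-2-methylpropanoate (4a,8a-cis-fused; C4a, C7, C8 as in the target; C3 either) | C=C[C@@]12OC(=O)C(C)O[C@]1(C)CC[C@@H](C(C)(C)C(=O)OC(C)(C)C)[C@]2(C)CC(=O)OC(C)(C)C
A2 | alternative 1 | 5-(2-tert-butoxy-2-oxoethyl)-6-(1-tert-butoxy-2-methyl-1-oxopropan-2-yl)-2,5,8a-trimethyl-3,5,6,7,8,8a-hexahydro-2H-chromene-2-carboxylic acid (configuration as in the target) | OC(=O)[C@@]1(C)CC=C2[C@@](C)(CC(=O)OC(C)(C)C)[C@H](C(C)(C)C(=O)OC(C)(C)C)CC[C@@]2(C)O1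
A3 | alternative 2 | triethyl{[(3R,6E)-3,7-dimethylnona-1,6,8-trien-3-yl]oxy}silane | C=C/C(C)=C/CC[C@@](C)(O[Si](CC)(CC)CC)C=C
A4 | alternative 2 | methyl (3E)-2,2,4-trimethyl-5-oxopent-3-enoate | COC(=O)C(C)(C)/C=C(\C)C=O
A5 | alternative 2 | methyl 2-{6-formyl-4,6-dimethyl-5-[(3R)-3-methyl-3-[(triethylsilyl)oxy]pent-4-en-1-yl]cyclohex-3-en-1-yl}-2-methylpropanoate (ring configuration as in the target) | C=C[C@](C)(O[Si](CC)(CC)CC)CC[C@@H]1[C@@](C)(C=O)[C@H](C(C)(C)C(=O)OC)CC=C1C
A6 | alternative 3 | tert-butyl 2-{2-(2-tert-butoxy-2-oxoethyl)-3-[3-(1,3-dithian-2-ylidene)butyl]-4-hydroxy-2,4-dimethylcyclohexyl}-2-methylpropanoate (ring configuration as in the target) | CC(CC[C@@H]1[C@@](C)(CC(=O)OC(C)(C)C)[C@H](C(C)(C)C(=O)OC(C)(C)C)CC[C@@]1(C)O)=C1SCCCS1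
A7 | alternative 3 | tert-butyl 2-[5-(2-tert-butoxy-2-oxoethyl)-2-(2-methoxy-1,3-dithian-2-yl)-2,5,8a-trimethyloctahydro-2H-chromen-6-yl]-2-methylpropanoate (configuration as in the target) | COC1(SCCCS1)[C@@]2(C)CC[C@@H]3[C@@](C)(CC(=O)OC(C)(C)C)[C@H](C(C)(C)C(=O)OC(C)(C)C)CC[C@@]3(C)O2
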